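Numbering follows the eudesmane skeleton: ring A is C1–C2–C3–C4–C5–C10, ring B is C5–C6–C7–C8–C9–C10, C14 is the methyl on C10, C15 the methyl on C4, and C11 (with C12 and C13) is the side chain on C7. Compound numbers are those of the steps.

## Analysis of the target

The target 17 is a eudesmane: a decalin with the methyl C14 on the quaternary C10, the methyl C15 on C4, and on C7 a three-carbon side chain that is here a methyl acrylate (C11=C13, C12 as the ester). It has four stereocentres: C10 (methyl β, 10S), C7 (side chain β, H α, 7R), C4 (hydroxyl β, methyl α, 4R) and C3 (angeloyloxy β, 3S); C5 is trigonal because of the C5=C6 alkene. The oxygens on C3 and C4 are cis to each other and to C14, so they form one block that substrate control from ring A can build, whereas C7 lies 1,4 to C10 across ring B with nothing between them through which one centre could direct the other. The sensitive groups are the angelate, which turns into the E ester under nucleophilic, basic or acidic acyl-transfer conditions; the tertiary allylic alcohol at C4, which ionises in acid; the acrylate, a Michael acceptor; and H7, which is allylic to both C5=C6 and C11=C13, so that base or metal hydrides can move an alkene to C7=C11 and erase the stereocentre. The difficulty is therefore twofold: the remote C7/C10 pair must be set in absolute terms, and the oxidised C3–C4–C5–C6 array must be put on late and mildly around an unprotected acrylate. The feature on which the plan rests is that the fifteen skeletal carbons are an unbroken head-to-tail farnesyl chain closed by only two bonds, C6–C7 and C5–C10, with C7 and C10 in the configuration of the natural (+)-eudesmanes. A terpene cyclase can thus deliver the whole skeleton and both remote stereocentres in one operation, after which only oxidation-state changes at C12, C3, C4 and C5/C6 and one acylation remain.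

## Retrosynthetic reasoning

**C3–O acyl bond.** The target 17 is cut first at the ester oxygen on C3, giving the diol 14 (methyl 3β,4β-dihydroxyeudesma-5,11(13)-dien-12-oate) and angelic acid 15, the latter activated as the mixed anhydride 16. The angelate is the group most prone to isomerisation, so it goes on last. No protecting group is needed, because the C3 hydroxyl of 14 is secondary and equatorial while the C4 hydroxyl is tertiary. The forward reaction must acylate without Z-to-E isomerisation.

**C5=C6 alkene and C4 hydroxyl.** The tertiary allylic alcohol of 14 is traced back to the 4β,5β-epoxy alcohol 13: the C5–O bond is broken and a hydrogen is taken from C6. This is preferred to an addition to a C4 carbonyl because the configuration at C4 is then simply the face of an epoxide, and because C10 carries no hydrogen, so the new alkene can only be C5=C6. The forward reaction must open the epoxide at C5, not C4, and must not let the C5 centre rearrange.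

**Epoxide oxygen.** 13 comes from the allylic alcohol 12 by epoxidation on the face of the C3 hydroxyl. The β face is the one shielded by C14, so the oxygen has to be delivered by the hydroxyl, and this fixes that C3 must be β before the epoxidation.

**C3 stereocentre.** 12 is the 1,2-reduction product of the enone 11; hydride approach from the open α face gives the equatorial 3β-alcohol. The reduction must leave the acrylate alone.

**C3 oxygen.** The carbonyl of 11 is introduced by allylic C–H oxidation of the tetrasubstituted alkene of 10 (methyl isocostate). Placing the alkene at C4=C5 serves twice: it activates C3 now and is the site of the later epoxide. The forward reaction must choose C3 over C6 and C15.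

**Alkene position and ester.** 10 is the acid-equilibrated isomer of the exocyclic alkene 9, the methyl ester of β-costic acid 8. The isomerisation removes the C5 stereocentre, which the target does not have, and makes it unimportant which ring-A alkene isomer the cyclisation releases.

**C12 oxidation.** 8 is the C12 acid of (+)-β-selinene 5; three oxidation levels are added at the isopropenyl methyl through β-costol 6 and β-costal 7. An oxidase is proposed because 5 has two 1,1-disubstituted alkenes that chemical allylic oxidants do not tell apart cleanly.

**C5–C10 and C6–C7 (key disconnection).** Cutting these two bonds of 5 opens both rings and gives the acyclic chain of farnesyl diphosphate 3, with germacrene A 4 as the monocyclic stage in between. No other pair of cuts removes both rings and all three stereocentres of 5 and leaves an achiral precursor that is made in two steps. The forward reaction must fold the chain in one absolute sense and close first the ten-membered ring and then the two six-membered rings.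

**C–O bond of the diphosphate.** 3 is made from farnesyl chloride 2, and this from commercial (2E,6E)-farnesol 1. The only demand is that the 2E geometry and the primary allylic position are kept.

## Alternatives that were turned down

**Alternative 1:** Ring B is cut at C5–C10 and C8–C9. This leads back to methacrolein A2 (C9, C10, C14 and the formyl carbon as C1) and an enantiopure 2-silyloxydiene A3 that already carries C4 with its methyl, a silyl-protected hydroxyl and an ethynyl group. In the forward sense a chiral oxazaborolidinium Lewis acid would bind the aldehyde of A2 and steer the [4+2] addition to the cyclohexene A1, in which C10 is quaternary and C7 is a silyl enol ether.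
- For it: the absolute configuration of C10 comes from a small-molecule catalyst, the tertiary carbinol C4 enters complete, everything is ordinary solution chemistry that scales, and analogues are easy to reach. On these points it is stronger than the chosen plan.
- Against it: C4 and C10 are set by two independent stereochemical elements, with a possible mismatched pairing. The C5 stereocentre made by the cycloaddition is later erased. Ring A still has to be closed between C1 and the alkyne carbon C2, after which C1 must lose its oxygen and C3 must gain one with the right configuration. C7 with its acrylate must be installed from a ring ketone at a position that ends up doubly allylic.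
- Comparison: the work after A1 would be about twice as long as the whole chosen route. The chosen route needs an enzyme, but in return delivers all fifteen carbons and C7/C10 in one step.

**Alternative 2:** The C9–C10 bond and the C5=C6 alkene are disconnected, which is a Robinson annulation of ring B onto 3-methylcyclohexane-1,2-dione A5 with methyl vinyl ketone A6. A chiral primary amine salt would mediate the Michael addition at the methyl-bearing carbon (C10), and aldol condensation of the new methyl ketone onto the neighbouring carbonyl (C5) would give the enedione A4.
- For it: two cheap achiral materials, one or two operations, C10 set catalytically, the C5=C6 alkene already in its final place and a carbonyl at C4 ready for methyl addition. In material cost and in having C5=C6 from the start it beats the chosen plan, which must isomerise an epoxide to obtain that alkene.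
- Against it: C7 arrives as an enone carbonyl and must become a CH stereocentre bearing the acrylate while C5=C6 stays in place, with only the remote C10 to control the face. C3 needs α-oxygenation of the C4 ketone before a diastereoselective methyl addition. The regiochemistry of the Michael step (which enol carbon of the unsymmetrical dione) and of the aldol step must both be held.
- Comparison: the hard problem of the target, C7 relative to C10, is left unsolved, whereas the cyclase sets both in the same event. The work after A4 would clearly exceed the eight functional-group steps of the chosen route.

**Alternative 3:** The C9–C10 bond is cut, with ring A taken back to a phenol. A8 carries the hydroxyl on C3, methyls on C4 and C10, and on C5 a chain C6–C9 with the C7 stereocentre (isopropenyl) and a primary mesylate on C9. A tert-butoxide base would form the phenolate, whose para carbon C10 displaces the mesylate, closing ring B and giving the cross-conjugated dienone A7.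
- For it: the C3 oxygen and the C4=C5 alkene are present from the outset, so the regiochemical question of the allylic oxidation in step 7 does not arise; on this point the alternative is stronger. C7 can come from the chiral pool, and A7 is one conjugate reduction away from an enone of the type of 11 that still has an isopropenyl group.
- Against it: the configuration of C10 depends on 1,4-induction from C7 through the chair-like transition state of the ring closure. The ortho carbon C4 can also reach C9 through a six-membered ring, which would give a linearly conjugated dienone. A8 needs a multistep enantioselective synthesis. Afterwards C1=C2 must be reduced without touching the isopropenyl group, which then still has to be oxidised to the acrylate chemically next to an enone.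
- Comparison: from that point the end game would be the same as here, so the alternative is longer overall and less secure on C10. The chosen strategy offers enzyme-fixed C7 and C10 at the price of a less certain C3 oxidation.

Key step: step 3

Remark: 3 is drawn as the free acid and handled as its trisammonium salt; the recombinant cyclase and the P450-expressing yeast are treated as catalysts prepared by standard heterologous expression, and the cyclase is taken to be a plant β-selinene synthase of the (+)-series, whose product is to be checked against authentic (+)-β-selinene.

## Route

Step 1
Reactants: 1 (2E,6E)-farnesol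
Product: 2 (2E,6E)-farnesyl chloride
Conditions: NCS, Me2S, CH2Cl2, −40 to 0 °C
Reagents that add atoms: N-chlorosuccinimide, O=C1CCC(=O)N1Cl
Why: Corey–Kim chlorination: the alkoxysulfonium salt of the primary allylic alcohol is displaced by chloride at C1 without allylic transposition or loss of the 2E geometry, and the neutral conditions spare the other trisubstituted alkenes.

Step 2
Reactants: 2 (2E,6E)-farnesyl chloride
Product: 3 (2E,6E)-farnesyl diphosphate
Conditions: (n-Bu4N)3HP2O7, MeCN, rt; then cation exchange (NH4+ form), cellulose chromatography, lyophilisation
Reagents that add atoms: tris(tetrabutylammonium) hydrogen diphosphate, CCCC[N+](CCCC)(CCCC)CCCC.CCCC[N+](CCCC)(CCCC)CCCC.CCCC[N+](CCCC)(CCCC)CCCC.OP(=O)([O-])OP(=O)([O-])[O-]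
Why: SN2 displacement of a primary allylic chloride by the soluble diphosphate anion in a dipolar aprotic solvent, the standard preparation of prenyl diphosphates; direct attack at C1 keeps the 2E,6E geometry.

Step 3
Reactants: 3 (2E,6E)-farnesyl diphosphate
Product: 5 (+)-β-selinene, via enzyme-bound (+)-germacrene A 4 (not isolated)
Conditions: recombinant (+)-β-selinene synthase, MgCl2, HEPES buffer pH 7.5, DTT, 10% glycerol, pentane overlay, 30 °C
Reagents that add atoms: none
Why: Divalent magnesium bound to the diphosphate triggers ionisation of 3 to the allyl cation; the distal alkene adds through its less substituted carbon (the future C7) to C6, which closes the ten-membered ring and leaves a tertiary cation on C11, and loss of a methyl proton gives bound 4. Reprotonation of 4 at C1 places a tertiary cation on C10, the C4=C5 alkene adds through C5 across the ring (bond C5–C10, tertiary cation on C4) and loss of a C15 proton releases 5. The reaction type is the cation–olefin cascade of class 1 terpene synthases; the closest reactions without an enzyme are the acid-induced transannular cyclisation of germacrenes and Brønsted-acid polyene cyclisation. The ten-membered ring closes by addition of the allyl cation to the distal alkene in the exo, Markovnikov sense; rings A and B then arise together from the one transannular bond, which is 6-endo for ring A and 6-exo for ring B with respect to the C4=C5 alkene. C7 is set in the first closure by the alkene face that the pocket holds against C6. C5 and C10 are set in the second closure by the chair–chair fold of bound 4, which gives the trans ring fusion with the C10 methyl β and H5 α. The step needs the ten- and not the eleven-membered first ring, reprotonation at C1 and a single enantiomeric fold; the substrate has no bias for any of these, so all of them rest on the shape of the active site. Which proton is lost at the end is unimportant, because step 6 funnels the double-bond isomers of ring A into one compound.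

Step 4
Reactants: 5 (+)-β-selinene
Product: 8 β-costic acid, via β-costol 6 (not isolated), via β-costal 7 (not isolated)
Conditions: resting S. cerevisiae cells expressing a CYP71-family sesquiterpene C12 oxidase and a cytochrome P450 reductase, air, glucose, phosphate buffer pH 7.4, 30 °C; then pH 3, EtOAc
Reagents that add atoms: dioxygen, O=O
Why: Cytochrome P450 allylic hydroxylation carried through three rounds (methyl to alcohol to aldehyde to acid), the reaction that germacrene A oxidase and amorphadiene oxidase perform on the isopropenyl methyl of their sesquiterpene substrates; 8 is the metabolite that plants producing 5 derive from it, so an oxidase fitting this substrate exists. The enzyme pocket, not intrinsic reactivity, picks C12 over the allylic C3 of the other 1,1-disubstituted alkene.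

Step 5
Reactants: 8 β-costic acid
Product: 9 methyl β-costate
Conditions: MeI, K2CO3, DMF, rt
Reagents that add atoms: iodomethane, CI
Why: O-alkylation of the carboxylate (SN2 on iodomethane); the mild base at room temperature leaves both 1,1-disubstituted alkenes in place, and the ester removes the acidic proton before the acid- and metal-mediated steps.

Step 6
Reactants: 9 methyl β-costate
Product: 10 methyl isocostate
Conditions: p-TsOH·H2O (cat.), toluene, 80 °C
Reagents that add atoms: none
Why: Acid-catalysed alkene isomerisation: protonation at the exocyclic C15 gives the tertiary C4 cation and loss of H5 gives the tetrasubstituted C4=C5 alkene, the thermodynamic isomer; the acrylate alkene is too electron-poor to be protonated, so the side chain stays 11(13). C5 ceases to be a stereocentre, as the target requires.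

Step 7
Reactants: 10 methyl isocostate
Product: 11 methyl 3-oxoeudesma-4,11(13)-dien-12-oate
Conditions: CrO3, 3,5-dimethylpyrazole, CH2Cl2, −20 °C
Reagents that add atoms: chromium trioxide, O=[Cr](=O)=O
Why: Allylic C–H oxidation of a ring alkene to the enone by the pyrazole complex of hexavalent chromium; C3 should be preferred over C6 because the axial H6β is 1,3-diaxial to the C14 methyl and C6 is flanked by the substituted C7, as in the C7-over-C4 preference of steroidal 5-enes, and the primary C15 hydrogens are less reactive. The electron-poor acrylate is inert.

Step 8
Reactants: 11 methyl 3-oxoeudesma-4,11(13)-dien-12-oate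
Product: 12 methyl 3β-hydroxyeudesma-4,11(13)-dien-12-oate
Conditions: NaBH4, CeCl3·7H2O, MeOH, −78 to −20 °C
Reagents that add atoms: none
Why: Luche 1,2-reduction: the cerium-activated borohydride attacks the ketone and not C5 or the acrylate, and approaches axially from the α face away from the C14 methyl, giving the equatorial 3β-alcohol (new stereocentre C3 by substrate control, as with steroidal 4-en-3-ones).

Step 9
Reactants: 12 methyl 3β-hydroxyeudesma-4,11(13)-dien-12-oate
Product: 13 methyl 4β,5β-epoxy-3β-hydroxyeudesm-11(13)-en-12-oate
Conditions: VO(acac)2 (cat.), t-BuOOH, CH2Cl2, 0 °C to rt
Reagents that add atoms: tert-butyl hydroperoxide, CC(C)(C)OO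
Why: Hydroxyl-directed epoxidation: the vanadium alkoxide of the 3β-hydroxyl delivers the peroxide oxygen to the same (β) face of the tetrasubstituted alkene, setting C4 and C5 and overriding the shielding of that face by C14. The acrylate has no directing hydroxyl and is electron-poor, so it does not react.

Step 10
Reactants: 13 methyl 4β,5β-epoxy-3β-hydroxyeudesm-11(13)-en-12-oate
Product: 14 methyl 3β,4β-dihydroxyeudesma-5,11(13)-dien-12-oate
Conditions: Ti(OiPr)4, CH2Cl2, rt; then 10% aq. tartaric acid
Reagents that add atoms: none
Why: Titanium-mediated rearrangement of a 2,3-epoxy alcohol to an allylic 1,2-diol: tetravalent titanium held on the C3 alkoxide activates the epoxide oxygen, the bond to the fully substituted distal carbon C5 breaks and an alkoxide ligand removes the syn H6; C10 carries no hydrogen, so only the C5=C6 alkene can form. The C4–O bond is not touched, so the 4β-hydroxyl keeps the configuration set in step 9.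

Step 11
Reactants: 14 methyl 3β,4β-dihydroxyeudesma-5,11(13)-dien-12-oate; 15 angelic acid
Product: 17 methyl 3β-angeloyloxy-4β-hydroxyeudesma-5,11(13)-dien-12-oate, via angelic 2,4,6-trichlorobenzoic anhydride 16 (not isolated)
Conditions: 15, 2,4,6-trichlorobenzoyl chloride, Et3N, toluene, rt; then 14, toluene, 80 °C
Reagents that add atoms: none
Why: Yamaguchi-type mixed-anhydride esterification run without a nucleophilic catalyst: the ortho chlorines block the aroyl carbonyl, so the equatorial secondary 3β-hydroxyl attacks the angeloyl carbonyl, and no acylpyridinium or amine adduct forms that could turn the Z ester into its E isomer. The tertiary 4β-hydroxyl is too hindered to be acylated.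

## Compound list

1 | (2E,6E)-farnesol | CC(C)=CCC/C(C)=C/CC/C(C)=C/CO | starting material
2 | (2E,6E)-farnesyl chloride | CC(C)=CCC/C(C)=C/CC/C(C)=C/CCl | intermediate
3 | (2E,6E)-farnesyl diphosphate (drawn as the free acid) | CC(C)=CCC/C(C)=C/CC/C(C)=C/COP(=O)(O)OP(=O)(O)O | intermediate
4 | (+)-germacrene A, (7R)-germacra-1(10)E,4E,11-triene (enzyme-bound) | CC(=C)[C@H]1C/C=C(C)/CC/C=C(C)/CC1 | intermediate
5 | (+)-β-selinene, (5S,7R,10R)-eudesma-4(15),11-diene | CC(=C)[C@H]1C[C@H]2C(=C)CCC[C@]2(C)CC1 | intermediate
6 | β-costol, eudesma-4(15),11(13)-dien-12-ol | OCC(=C)[C@H]1C[C@H]2C(=C)CCC[C@]2(C)CC1 | intermediate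
7 | β-costal, eudesma-4(15),11(13)-dien-12-al | O=CC(=C)[C@H]1C[C@H]2C(=C)CCC[C@]2(C)CC1 | intermediate
8 | β-costic acid, eudesma-4(15),11(13)-dien-12-oic acid | C=C(C(=O)O)[C@H]1C[C@H]2C(=C)CCC[C@]2(C)CC1 | intermediate
9 | methyl β-costate | C=C(C(=O)OC)[C@H]1C[C@H]2C(=C)CCC[C@]2(C)CC1 | intermediate
10 | methyl isocostate, methyl eudesma-4,11(13)-dien-12-oate | C=C(C(=O)OC)[C@H]1CC2=C(C)CCC[C@]2(C)CC1 | intermediate
11 | methyl 3-oxoeudesma-4,11(13)-dien-12-oate | C=C(C(=O)OC)[C@H]1CC2=C(C)C(=O)CC[C@]2(C)CC1 | intermediate
12 | methyl 3β-hydroxyeudesma-4,11(13)-dien-12-oate | C=C(C(=O)OC)[C@H]1CC2=C(C)[C@@H](O)CC[C@]2(C)CC1 | intermediate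
13 | methyl 4β,5β-epoxy-3β-hydroxyeudesm-11(13)-en-12-oate | C=C(C(=O)OC)[C@H]1C[C@]23O[C@@]2(C)[C@@H](O)CC[C@]3(C)CC1 | intermediate
14 | methyl 3β,4β-dihydroxyeudesma-5,11(13)-dien-12-oate (4α-methyl) | C=C(C(=O)OC)[C@H]1C=C2[C@](C)(CC[C@H](O)[C@]2(C)O)CC1 | intermediate
15 | angelic acid, (Z)-2-methylbut-2-enoic acid | C/C=C(/C)C(=O)O | starting material
16 | angelic 2,4,6-trichlorobenzoic anhydride | C/C=C(/C)C(=O)OC(=O)c1c(Cl)cc(Cl)cc1Cl | intermediate
17 | methyl (3S,4R,7R,10S)-3-[(Z)-2-methylbut-2-enoyloxy]-4-hydroxyeudesma-5,11(13)-dien-12-oate (3β-angeloyloxy, 4β-hydroxy; CNP0283268.1) | C=C(C(=O)OC)[C@H]1C=C2[C@](C)(CC[C@H](OC(=O)/C(C)=C\C)[C@]2(C)O)CC1 | target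

## Step count and least certain steps

Total step count: 11. Longest linear sequence: 11 steps (1 to 17); 15 enters in the last step.

**Step 3 (key step).** What may go wrong is early release of the monocyclic intermediate or of other cyclisation products from the active site, low turnover and product inhibition on preparative scale, evaporative loss of the hydrocarbon, or folding of the chain in the wrong enantiomeric sense by the enzyme chosen. The fallback divides the cascade between an enzyme and an acid. It sets out from 3, which is cyclised with a recombinant (+)-germacrene A synthase under the same buffer conditions; 4 is then isolated cold, because it undergoes Cope rearrangement on warming. The enzyme has then fixed C7, and brief treatment of 4 with a mild acid (silica gel or dilute AcOH in hexane) closes the C5–C10 bond through the same chair–chair conformer. This should give 5 together with its ring-A alkene isomers α-selinene F1 and selina-4,11-diene F2, all with the same C7 and C10. The mixture is carried through steps 4 and 5, which act far from ring A, as 8 with α-costic acid F3 and isocostic acid F4, and then as 9 with methyl α-costate F5 and 10. The acid of step 6 converts all of them into 10, where the fallback rejoins the route.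

**Step 4.** What may go wrong is poor uptake of the volatile, water-insoluble substrate by the cells, oxidation that stops at the alcohol or aldehyde level, hydroxylation at other positions, or refusal of the substrate by the oxidase chosen. The fallback is chemical and sets out from 5. Allylic metalation with n-BuLi/TMEDA should take place at the isopropenyl methyl, the only position that gives an allyl anion with two primary termini, to give 12-lithio-β-selinene F6. Trapping with B(OMe)3 gives the dimethyl allylboronate F7, and NaOH/H2O2 oxidises it to 6, which is now isolated. MnO2 in CH2Cl2 gives 7, and Pinnick oxidation (NaClO2, NaH2PO4, 2-methyl-2-butene, t-BuOH/H2O) gives 8, where the route is rejoined.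

**Step 7.** What may go wrong is competing oxidation at C6, over-oxidation to an ene-dione, or allylic transposition at the tetrasubstituted alkene. The fallback oxidises C3 while the alkene is still exocyclic, where C3 is the only allylic CH2, and moves the alkene afterwards. It sets out from 9. SeO2 (cat.)/t-BuOOH in CH2Cl2 should give methyl 3α-hydroxyeudesma-4(15),11(13)-dien-12-oate F8, and Dess–Martin periodinane the exocyclic enone methyl 3-oxoeudesma-4(15),11(13)-dien-12-oate F9. 1,4-Hydrosilylation with Et3SiH and RhCl(PPh3)3 (cat.), which prefers the s-cis enone to the acrylate, gives the regiodefined silyl enol ether methyl 3-(triethylsilyloxy)eudesma-3,11(13)-dien-12-oate F10. Saegusa–Ito oxidation with Pd(OAc)2 in MeCN, by β-hydride elimination of H5 from the C4-bound enolate of divalent palladium, then gives 11, where the route is rejoined; steps 6 and 7 are bypassed.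

**Step 10.** What may go wrong is capture of the developing C5 cation by isopropoxide, a 1,2-shift (ring contraction from C4 or methyl migration from C10), transesterification of the methyl ester by the titanium alkoxide, or simply slow opening of the hindered tetrasubstituted epoxide. The fallback replaces hydroxyl-delivered titanium by an external silyl Lewis acid and an external amidine base on the silylated substrate. It sets out from 13. TMSOTf and DBU in toluene (−78 °C to rt) silylate the C3 hydroxyl and the epoxide oxygen; the silyloxonium ion opens toward C5, because C4 is deactivated by the neighbouring C3–O bond, and the base removes H6. This should give methyl 3β,4β-bis(trimethylsilyloxy)eudesma-5,11(13)-dien-12-oate F11, and K2CO3 in MeOH at 0 °C removes both silyl groups to give 14, where the route is rejoined.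

**Step 11.** What may go wrong is Z-to-E isomerisation of the acyl group during activation or acyl transfer, and slow acylation next to the tertiary hydroxyl. The fallback builds the Z alkene on the molecule, so that no activated angeloyl species is ever present. It sets out from 14, whose 3β-hydroxyl is esterified (carbodiimide, cat. DMAP, CH2Cl2) with 2-[bis(2,2,2-trifluoroethoxy)phosphoryl]propanoic acid F12, obtained by saponification of its commercial ethyl ester. This gives the phosphonate ester F13 as a mixture of epimers at the phosphonate carbon. Still–Gennari olefination of F13 with acetaldehyde (KN(SiMe3)2, 18-crown-6, THF, −78 °C) should give the Z-trisubstituted enoate, that is 17; the phosphonate proton is far more acidic than the tertiary hydroxyl or H7, so one equivalent of base suffices.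

## Further compounds

F1 | step 3 | α-selinene, eudesma-3,11-diene | CC(=C)[C@H]1C[C@H]2C(C)=CCC[C@]2(C)CC1
F2 | step 3 | selina-4,11-diene | CC(=C)[C@H]1CC2=C(C)CCC[C@]2(C)CC1
F3 | step 3 | α-costic acid, eudesma-3,11(13)-dien-12-oic acid | C=C(C(=O)O)[C@H]1C[C@H]2C(C)=CCC[C@]2(C)CC1
F4 | step 3 | isocostic acid, eudesma-4,11(13)-dien-12-oic acid | C=C(C(=O)O)[C@H]1CC2=C(C)CCC[C@]2(C)CC1
F5 | step 3 | methyl α-costate | C=C(C(=O)OC)[C@H]1C[C@H]2C(C)=CCC[C@]2(C)CC1
F6 | step 4 | 12-lithio-β-selinene (allyllithium, TMEDA complex) | [Li]CC(=C)[C@H]1C[C@H]2C(=C)CCC[C@]2(C)CC1
F7 | step 4 | dimethyl eudesma-4(15),11(13)-dien-12-ylboronate | COB(OC)CC(=C)[C@H]1C[C@H]2C(=C)CCC[C@]2(C)CC1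
F8 | step 7 | methyl 3α-hydroxyeudesma-4(15),11(13)-dien-12-oate | C=C(C(=O)OC)[C@H]1C[C@H]2C(=C)[C@H](O)CC[C@]2(C)CC1
F9 | step 7 | methyl 3-oxoeudesma-4(15),11(13)-dien-12-oate | C=C(C(=O)OC)[C@H]1C[C@H]2C(=C)C(=O)CC[C@]2(C)CC1
F10 | step 7 | methyl 3-(triethylsilyloxy)eudesma-3,11(13)-dien-12-oate | C=C(C(=O)OC)[C@H]1C[C@H]2C(C)=C(O[Si](CC)(CC)CC)CC[C@]2(C)CC1
F11 | step 10 | methyl 3β,4β-bis(trimethylsilyloxy)eudesma-5,11(13)-dien-12-oate | C=C(C(=O)OC)[C@H]1C=C2[C@](C)(CC[C@H](O[Si](C)(C)C)[C@]2(C)O[Si](C)(C)C)CC1
F12 | step 11 | 2-[bis(2,2,2-trifluoroethoxy)phosphoryl]propanoic acid | CC(C(=O)O)P(=O)(OCC(F)(F)F)OCC(F)(F)F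
F13 | step 11 | methyl 3β-{2-[bis(2,2,2-trifluoroethoxy)phosphoryl]propanoyloxy}-4β-hydroxyeudesma-5,11(13)-dien-12-oate (epimers at the phosphonate carbon) | C=C(C(=O)OC)[C@H]1C=C2[C@](C)(CC[C@H](OC(=O)C(C)P(=O)(OCC(F)(F)F)OCC(F)(F)F)[C@]2(C)O)CC1
A1 | alternative 1 | 4-(tert-butyldimethylsilyloxy)-1-methyl-2-[2-(triethylsilyloxy)but-3-yn-2-yl]cyclohex-3-ene-1-carbaldehyde | O=C[C@]1(C)CCC(O[Si](C)(C)C(C)(C)C)=C[C@@H]1[C@@](C)(O[Si](CC)(CC)CC)C#C
A2 | alternative 1 | methacrolein | CC(=C)C=O
A3 | alternative 1 | (E)-2-(tert-butyldimethylsilyloxy)-5-methyl-5-(triethylsilyloxy)hepta-1,3-dien-6-yne | C=C(O[Si](C)(C)C(C)(C)C)/C=C/[C@@](C)(O[Si](CC)(CC)CC)C#C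
A4 | alternative 2 | 10-methyloctal-5-ene-4,7-dione (eudesmane numbering) | O=C1C=C2C(=O)CCC[C@]2(C)CC1
A5 | alternative 2 | 3-methylcyclohexane-1,2-dione | CC1CCCC(=O)C1=O
A6 | alternative 2 | methyl vinyl ketone | CC(=O)C=C
A7 | alternative 3 | eudesma-1,4,11-trien-3-one | CC(=C)[C@H]1CC2=C(C)C(=O)C=C[C@]2(C)CC1
A8 | alternative 3 | 3-[(3-hydroxy-2,6-dimethylphenyl)methyl]-4-methylpent-4-en-1-yl methanesulfonate | CC(=C)[C@H](CCOS(C)(=O)=O)Cc1c(C)c(O)ccc1C
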